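**Retrosynthetic overview**
1. Target 11 ⇐ aromatic (R)-dihydrobenzofuran 8 + 2 × prenyl bromide: alkylative dearomatisation at C5, done last, with both phenols unmasked in the same pot.
2. 8 ⇐ ortho-prenyl phenol 6: phenolate-directed asymmetric epoxidation and 5-exo C–O ring closure. This step makes the dihydrofuran ring and the only stereocentre.
3. 6 ⇐ 5 ⇐ 3 ⇐ phloroglucinol + isobutyryl chloride: bis-silylation (leaves only O2–H, which fixes the oxygen that closes the ring), C-prenylation, Friedel–Crafts acylation.
4. Ring order: the carbocycle is bought as phloroglucinol, the dihydrofuran ring is formed in step 4, and the carbocycle is dearomatised in step 5.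

**Assumptions**
- The (R,R)-ligand in step 4 is taken as the antipode that delivers oxygen to the si face of the alkene CH carbon. This sense of induction is a prediction for a new substrate class; it is to be confirmed by chiral HPLC and by the rotation of 11, and the (S,S)-ligand is used if it is reversed.
- The target is drawn as its chelated enol tautomer; the tautomers equilibrate.

**Step 1**
Reactants: 1 phloroglucinol; 2 isobutyryl chloride
Product: 3 2-methyl-1-(2,4,6-trihydroxyphenyl)propan-1-one (phlorisobutyrophenone)
Conditions: AlCl3 (3.5 equiv), CH2Cl2/MeNO2, 0 °C to 40 °C; aq HCl work-up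
Reagents that add atoms: none
Why: Friedel–Crafts acylation of the electron-rich triol; the new acyl group, held in an aluminium chelate, deactivates the ring so the reaction stops at the mono-ketone, and no stereocentre is formed.

**Step 2**
Reactants: 3 phlorisobutyrophenone; 4 prenyl bromide (0.95 equiv)
Product: 5 2-methyl-1-[2,4,6-trihydroxy-3-(3-methylbut-2-en-1-yl)phenyl]propan-1-one
Conditions: 10% aq KOH, 0 °C, 2 h; acidify; recover unreacted 3
Reagents that add atoms: none
Why: Phenolate C-alkylation in a protic medium, where hydrogen bonding to oxygen favours C- over O-attack; the two free ring carbons of 3 are equivalent, so only one mono-C-prenyl isomer can form, and a slight deficit of bromide limits di-prenylation.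

**Step 3**
Reactants: 5 3-prenylphlorisobutyrophenone
Product: 6 1-[4,6-bis(tert-butyldimethylsilyloxy)-2-hydroxy-3-(3-methylbut-2-en-1-yl)phenyl]-2-methylpropan-1-one
Conditions: TBSCl (2.2 equiv), imidazole (4 equiv), DMF, 0 °C to rt
Reagents that add atoms: tert-butyldimethylsilyl chloride (TBSCl), CC(C)(C)[Si](C)(C)Cl
Why: Regioselective phenol silylation; O4 (para to the ketone, not chelated) and O6 (ortho, unhindered) react, while O2 is flanked by acyl and prenyl and locked in the hydrogen bond to the ketone, so it is the one hydroxyl left free.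

**Step 4**
Reactants: 6 bis-silyl ortho-prenyl phenol
Product: 8 1-[(2R)-4,6-bis(tert-butyldimethylsilyloxy)-2-(2-hydroxypropan-2-yl)-2,3-dihydro-1-benzofuran-7-yl]-2-methylpropan-1-one, via (S)-epoxide 7 (not isolated)
Conditions: Hf(OtBu)4 (10 mol%), (1R,2R)-N,N′-dihydroxy-N,N′-bis(2,2-diphenylacetyl)cyclohexane-1,2-diamine (12 mol%), cumene hydroperoxide (1.5 equiv), DMPU (20 mol%), 4 Å MS, toluene, 0 °C to rt; then Et3N (2 equiv), 40 °C
Reagents that add atoms: cumene hydroperoxide, CC(C)(OO)c1ccccc1
Why: Proposed new method: phenolate-directed asymmetric epoxidation–cycloetherification, in which the only free phenol (O2) and the acyl oxygen chelate tetravalent hafnium that also carries the twofold-symmetric bishydroxamate and an η2-cumylperoxide, so oxygen is delivered intramolecularly through a seven-membered transition state to the single alkene on the si face of its CH carbon to give (S)-epoxide 7, and the O2 aryloxide (the only oxygen nucleophile next to the side chain) then opens the epoxide 5-exo-tet at the secondary carbon with inversion, forming the ring C–O bond and setting (R) at C2; the closest known reaction types are the hafnium- or zirconium-bishydroxamic acid asymmetric epoxidation of homoallylic and bishomoallylic alcohols and the VO(acac)2/tBuOOH epoxidation–cyclisation of bishomoallylic alcohols, neither of which has been shown for ortho-prenyl phenols or o-acylphenolate chelates.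

**Step 5**
Reactants: 8 bis-silyl (R)-dihydrobenzofuran; 4 prenyl bromide (2.3 equiv)
Product: 11 garcinielliptone HC, via free diphenol 9 (not isolated), via monoprenyl diphenol 10 (not isolated)
Conditions: NaOMe (4 equiv), MeOH, rt, 30 min; then 4, 0 °C to rt; aq HCl work-up to pH 3
Reagents that add atoms: none
Why: Methoxide cleaves both aryl silyl ethers, and the resulting polyphenolate is C-alkylated twice at C5, the only unsubstituted ring carbon and ortho to both O4 and O6, the second alkylation being a lupulone-type alkylative dearomatisation that gives the acidic enol-dione; the ether stereocentre at C2 has no acidic hydrogen or elimination pathway and is untouched.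

**Compound list**
1 | phloroglucinol (benzene-1,3,5-triol) | Oc1cc(O)cc(O)c1 | starting material
2 | isobutyryl chloride (2-methylpropanoyl chloride) | CC(C)C(Cl)=O | starting material
3 | 2-methyl-1-(2,4,6-trihydroxyphenyl)propan-1-one (phlorisobutyrophenone) | CC(C)C(=O)c1c(O)cc(O)cc1O | intermediate
4 | prenyl bromide (1-bromo-3-methylbut-2-ene) | CC(C)=CCBr | starting material
5 | 2-methyl-1-[2,4,6-trihydroxy-3-(3-methylbut-2-en-1-yl)phenyl]propan-1-one | CC(C)C(=O)c1c(O)cc(O)c(CC=C(C)C)c1O | intermediate
6 | 1-[4,6-bis(tert-butyldimethylsilyloxy)-2-hydroxy-3-(3-methylbut-2-en-1-yl)phenyl]-2-methylpropan-1-one | CC(C)C(=O)c1c(O[Si](C)(C)C(C)(C)C)cc(O[Si](C)(C)C(C)(C)C)c(CC=C(C)C)c1O | intermediate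
7 | 1-[4,6-bis(tert-butyldimethylsilyloxy)-3-{[(2S)-3,3-dimethyloxiran-2-yl]methyl}-2-hydroxyphenyl]-2-methylpropan-1-one (not isolated) | CC(C)C(=O)c1c(O[Si](C)(C)C(C)(C)C)cc(O[Si](C)(C)C(C)(C)C)c(C[C@@H]2OC2(C)C)c1O | intermediate
8 | 1-[(2R)-4,6-bis(tert-butyldimethylsilyloxy)-2-(2-hydroxypropan-2-yl)-2,3-dihydro-1-benzofuran-7-yl]-2-methylpropan-1-one | CC(C)C(=O)c1c(O[Si](C)(C)C(C)(C)C)cc(O[Si](C)(C)C(C)(C)C)c2c1O[C@@H](C(C)(C)O)C2 | intermediate
9 | 1-[(2R)-4,6-dihydroxy-2-(2-hydroxypropan-2-yl)-2,3-dihydro-1-benzofuran-7-yl]-2-methylpropan-1-one (not isolated) | CC(C)C(=O)c1c(O)cc(O)c2c1O[C@@H](C(C)(C)O)C2 | intermediate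
10 | 1-[(2R)-4,6-dihydroxy-2-(2-hydroxypropan-2-yl)-5-(3-methylbut-2-en-1-yl)-2,3-dihydro-1-benzofuran-7-yl]-2-methylpropan-1-one (not isolated) | CC(C)C(=O)c1c(O)c(CC=C(C)C)c(O)c2c1O[C@@H](C(C)(C)O)C2 | intermediate
11 | garcinielliptone HC; (2R)-7-(1-hydroxy-2-methylpropylidene)-2-(2-hydroxypropan-2-yl)-5,5-bis(3-methylbut-2-en-1-yl)-2,3-dihydro-1-benzofuran-4,6(5H,7H)-dione, chelated enol tautomer | CC(C)=CCC1(CC=C(C)C)C(=O)C2=C(O[C@@H](C(C)(C)O)C2)/C(=C(/O)C(C)C)C1=O | target

**Step count**
Total steps: 5. Longest linear sequence: 5 (1 → 3 → 5 → 6 → 8 → 11).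

**Three steps most likely to fail, with fallbacks**

Step 4 (the proposed new step). Risks are low turnover or low ee with a phenolate instead of an alkoxide as directing group, 6-endo opening of the epoxide to a chromanol under Lewis acid, and Dakin-type oxidation of the aryl ketone. The fallback uses known chemistry, sets out from 5 and returns at 9.
- BnBr (2.1 equiv), K2CO3, acetone gives 1-[4,6-bis(benzyloxy)-2-hydroxy-3-(3-methylbut-2-en-1-yl)phenyl]-2-methylpropan-1-one F1; the chelated O2–H again stays free.
- Shi epoxidation with the enantiomer of the D-fructose-derived Shi ketone (made from L-sorbose), Oxone (2KHSO5·KHSO4·K2SO4), K2CO3 buffer, MeCN/dimethoxymethane/H2O, 0 °C gives the (S)-epoxide dibenzyl ether F2. The D-fructose ketone gives the (R)-epoxide of RCH2CH=CMe2 alkenes, so its antipode is needed.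
- The basic medium, or K2CO3 in MeOH, closes the epoxide 5-exo with inversion to the (R)-dihydrobenzofuran dibenzyl ether F3.
- H2, Pd/C, EtOAc removes both benzyl groups to give diphenol 9, which is isolated and taken through the alkylation of step 5 without the silyl cleavage.

Step 5. Risks are O-prenylation, over-alkylation of the acidic product and a modest yield in the dearomatising second alkylation. The fallback sets out from 8 and returns at 11.
- Tetrabutylammonium fluoride in THF gives diphenol 9, isolated here.
- Tsuji–Trost alkylative dearomatisation with allyl methyl carbonate (2.2 equiv) and Pd(PPh3)4 (zerovalent palladium, 5 mol%) in THF at rt gives, through the 5-allyl diphenol F4, the gem-diallyl analogue of the target F5.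
- Double cross-metathesis with excess 2-methylbut-2-ene and second-generation Grubbs catalyst, RuCl2(=CHPh)(PCy3)(SIMes), in CH2Cl2 at 40 °C turns both allyl groups into prenyl groups and gives 11.

Step 2. Risks are mixtures of mono-, di- and O-prenylated material and a low mass return. The fallback sets out from 3 and returns at 5.
- Friedel–Crafts-type prenylation with 2-methylbut-3-en-2-ol and BF3·OEt2 in dioxane at rt, stopped at partial conversion, gives 5 by electrophilic substitution with the dimethylallyl cation instead of phenolate alkylation. It makes no compound outside the list (F0).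

**Further compounds**
F1 | step 4 | 1-[4,6-bis(benzyloxy)-2-hydroxy-3-(3-methylbut-2-en-1-yl)phenyl]-2-methylpropan-1-one | CC(C)C(=O)c1c(OCc2ccccc2)cc(OCc2ccccc2)c(CC=C(C)C)c1O
F2 | step 4 | 1-[4,6-bis(benzyloxy)-3-{[(2S)-3,3-dimethyloxiran-2-yl]methyl}-2-hydroxyphenyl]-2-methylpropan-1-one | CC(C)C(=O)c1c(OCc2ccccc2)cc(OCc2ccccc2)c(C[C@@H]2OC2(C)C)c1O
F3 | step 4 | 1-[(2R)-4,6-bis(benzyloxy)-2-(2-hydroxypropan-2-yl)-2,3-dihydro-1-benzofuran-7-yl]-2-methylpropan-1-one | CC(C)C(=O)c1c(OCc2ccccc2)cc(OCc2ccccc2)c2c1O[C@@H](C(C)(C)O)C2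
F4 | step 5 | 1-[(2R)-4,6-dihydroxy-2-(2-hydroxypropan-2-yl)-5-(prop-2-en-1-yl)-2,3-dihydro-1-benzofuran-7-yl]-2-methylpropan-1-one | CC(C)C(=O)c1c(O)c(CC=C)c(O)c2c1O[C@@H](C(C)(C)O)C2
F5 | step 5 | (2R)-7-(1-hydroxy-2-methylpropylidene)-2-(2-hydroxypropan-2-yl)-5,5-bis(prop-2-en-1-yl)-2,3-dihydro-1-benzofuran-4,6(5H,7H)-dione | C=CCC1(CC=C)C(=O)C2=C(O[C@@H](C(C)(C)O)C2)/C(=C(/O)C(C)C)C1=O
F0 | step 2 | none | none
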